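## Retrosynthetic overview

1. Target 28 ⇐ 26: the tertiary formate and the free C3–OH are unveiled last; the C8 methylidene comes from a C8 ketone (25) and the 2-methoxy-4-pyranone from a 4-hydroxy-2-pyranone (24) by O-methylation.
2. C9–C11 bond: Mannich base 19 is joined to pyranone 22 (made from 20 and 21); the C10 methyl and the C9 enol ether come from conjugate methylation of enone 17.
3. Key step: enone 17 ⇐ anisole 14 by Birch dearomatization of the fully functionalized arene, then amine-catalysed enone transposition that sets C5; the dearomatized ring then takes up C5, C10 and C9 in sequence.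
4. Tetralin 14 ⇐ tetralone 5: C4 (quaternary) by a deracemizing Michael addition of a chiral imine, C3 by CBS reduction; 5 comes from 6-methoxy-1-tetralone 1.
5. Ring order: ring A (saturated ring of 1) and ring B (the arene of 1) are present from the start and ring B is dearomatized late; the pyranone ring is built separately and attached at C11.

Assumption: the stereochemistry is taken literally from the SMILES, i.e. a cis-fused decalin (H5 and the C10 methyl on the same face), (3S,4R,5R,9S,10S) in the locants below; the senses of induction of the chiral amine and the CBS catalyst are assigned from the accepted models of the parent reactions, while that of the cinchona amine is not assigned in advance.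

Locants: compounds 1–14 use tetralin locants. From 15 on, decalin locants are used: ring A = C1, C2, C3, C4, C5, C10; ring B = C5, C6, C7, C8, C9, C10; C11 = CH2 on C9. Tetralin C1, C2, C6 correspond to decalin C4, C3, C8.

## Route

Step 1
Reactants: 1 6-methoxy-1-tetralone
Product: 3 7-methoxy-4-methyl-1,2-dihydronaphthalene, via tertiary alcohol 2 (not isolated)
Conditions: MeMgBr, THF, 0 °C → rt; then TsOH (cat.), toluene, 80 °C
Reagents that add atoms: methylmagnesium bromide, C[Mg]Br
Why: Grignard 1,2-addition to the aryl ketone followed by acid-catalysed dehydration of the tertiary benzylic alcohol; no stereocentre is formed.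

Step 2
Reactants: 3 7-methoxy-4-methyl-1,2-dihydronaphthalene
Product: 5 rac-6-methoxy-1-methyl-2-tetralone, via epoxide 4 (not isolated)
Conditions: mCPBA, NaHCO3, CH2Cl2, 0 °C; then BF3·OEt2 (cat.), −20 °C
Reagents that add atoms: 3-chloroperbenzoic acid, O=C(OO)c1cccc(Cl)c1
Why: Prilezhaev epoxidation of the electron-rich styrene, then Meinwald rearrangement (p-methoxybenzylic cation, 1,2-hydride shift) moves the carbonyl to C2; the C1 centre is racemic and enolizable, which the next step exploits.

Step 3
Reactants: 5 rac-6-methoxy-1-methyl-2-tetralone; 6 (R)-1-phenylethylamine; 7 methyl acrylate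
Product: 10 methyl 3-[(1R)-6-methoxy-1-methyl-2-oxo-tetralin-1-yl]propanoate, via ketimine 8 (not isolated), via adduct imine 9 (not isolated)
Conditions: 6, TsOH (cat.), toluene, reflux (−H2O); 7, THF, 40 °C; then 20% aq. AcOH, rt
Reagents that add atoms: methyl acrylate 7, C=CC(=O)OC; water, O
Why: d'Angelo–Pfau deracemizing Michael addition: the arene-conjugated secondary enamine tautomer of the chiral imine adds to the acrylate through a compact aza-ene-like transition state on the face anti to the phenyl group of the auxiliary, which sets the quaternary centre as (R) (C4 of the target); hydrolysis returns the amine.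

Step 4
Reactants: 10 methyl 3-[(1R)-6-methoxy-1-methyl-2-oxo-tetralin-1-yl]propanoate
Product: 12 cis-fused δ-lactone of the (1R,2S)-hydroxy ester, via hydroxy ester 11 (not isolated)
Conditions: (R)-Me-CBS oxazaborolidine (10 mol %), BH3·SMe2, THF, −20 °C; MeOH; then TsOH (cat.), CH2Cl2, rt
Reagents that add atoms: none
Why: Corey–Bakshi–Shibata reduction with the quaternary carbon as the large group, so the (R)-catalyst gives the (2S)-carbinol (OH cis to the ester chain, reagent control on a ketone the ester cannot compete with at −20 °C); acid closes the δ-lactone.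

Step 5
Reactants: 12 cis-fused δ-lactone
Product: 13 (1R,2S)-1-(3-hydroxy-3-methylbutyl)-6-methoxy-1-methyl-tetralin-2-ol
Conditions: MeMgBr (4 equiv), THF, 0 °C → rt; aq. NH4Cl
Reagents that add atoms: methylmagnesium bromide, C[Mg]Br
Why: double Grignard addition to the lactone carbonyl (through the methyl ketone) builds the dimethyl carbinol and releases the C2 alkoxide; no stereocentre is touched.

Step 6
Reactants: 13 (1R,2S)-1-(3-hydroxy-3-methylbutyl)-6-methoxy-1-methyl-tetralin-2-ol
Product: 14 2-O-TBS ether of diol 13 (tertiary OH free)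
Conditions: TBSOTf (1.1 equiv), 2,6-lutidine, CH2Cl2, −78 °C
Reagents that add atoms: tert-butyldimethylsilyl triflate, CC(C)(C)[Si](C)(C)OS(=O)(=O)C(F)(F)F
Why: silylation with the silyl triflate at −78 °C is selective for the secondary over the tertiary hydroxyl; this differentiates the two alcohols for the late formylation.

Step 7
Reactants: 14 2-O-TBS ether of diol 13
Product: 16 (3S,4R)-3-(TBSO)-4-(3-hydroxy-3-methylbutyl)-4-methyl-decal-5(10)-en-8-one, via dienol ether 15 (not isolated)
Conditions: Li, NH3(l), t-BuOH, THF, −78 → −33 °C; NH4Cl; then (CO2H)2, THF–H2O, rt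
Reagents that add atoms: water, O
Why: Birch reduction (key step) on the arene that already carries both oxygenated stereocentres: the anisole ring takes up two electrons and two protons at C9 and C6 so that the OMe- and alkyl-bearing carbons stay sp2, and oxalic acid hydrolyses only the enol ether to the β,γ-unsaturated ketone without moving the C5=C10 double bond; the silyl ether and the tertiary alcohol are inert to Li/NH3 and no stereocentre is formed.

Step 8
Reactants: 16 (3S,4R)-decal-5(10)-en-8-one
Product: 17 (3S,4R,5R)-3-(TBSO)-4-(3-hydroxy-3-methylbutyl)-4-methyl-decal-9-en-8-one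
Conditions: 9-amino-9-deoxy-epi-quinine or 9-amino-9-deoxy-epi-quinidine (10 mol %, using the matched pseudoenantiomer that gives 17), 2-nitrobenzoic acid (20 mol %), toluene, rt
Reagents that add atoms: none
Why: enantioselective olefin isomerization by cooperative iminium–base catalysis: the primary amine forms the C8 iminium, the C9 proton is shuttled through the dienamine to C5, and it is delivered to the α-face anti to the pseudo-axial C4 side chain (the substrate's own modest preference, reinforced by the catalyst), which fixes (5R).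

Step 9
Reactants: 17 (3S,4R,5R)-decal-9-en-8-one
Product: 19 (3S,4R,5R,10R)-9-(dimethylaminomethyl)-3-(TBSO)-4-(3-hydroxy-3-methylbutyl)-4,10-dimethyl-decalin-8-one (cis-fused; C9 epimers), via silyl enol ether 18 (not isolated)
Conditions: Me2CuLi, TMSCl, THF, −78 → −40 °C; then CH2=NMe2+ I−, CH2Cl2, rt; citric acid, MeOH; aq. NaHCO3
Reagents that add atoms: lithium dimethylcuprate, [Li+].C[Cu-]C; Eschenmoser's salt, C=[N+](C)C.[I-]
Why: TMSCl-accelerated cuprate 1,4-addition puts the methyl on C10 cis to H5 (the known cis selectivity of Δ1(9)-2-octalones, helped here because the opposite face is screened by the axial C4 side chain), giving the cis-fused quaternary centre; the regiodefined C8 silyl enol ether then undergoes a Mannich reaction at C9.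

Step 10
Reactants: 20 malonyl dichloride; 21 methyl acetoacetate
Product: 22 methyl 4-hydroxy-2-methyl-6-oxo-6H-pyran-3-carboxylate
Conditions: CH2Cl2, rt → 40 °C (−HCl)
Reagents that add atoms: malonyl dichloride 20, O=C(Cl)CC(=O)Cl; methyl acetoacetate 21, COC(=O)CC(C)=O
Why: cyclocondensation: C-acylation of the β-keto ester by one acyl chloride and O-acylation of its enol by the other closes the 4-hydroxy-2-pyranone ring.

Step 11
Reactants: 19 Mannich base; 22 methyl 4-hydroxy-2-methyl-6-oxo-6H-pyran-3-carboxylate
Product: 24 methyl 4-hydroxy-2-methyl-6-oxo-5-{[(3S,4R,5R,9R,10R)-3-(TBSO)-4-(3-hydroxy-3-methylbutyl)-4,10-dimethyl-8-oxo-decalin-9-yl]methyl}-6H-pyran-3-carboxylate, via methylidene ketone 23 (not isolated)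
Conditions: toluene, 100 °C, N2 sweep (−Me2NH)
Reagents that add atoms: pyranone 22, COC(=O)c1c(C)oc(=O)cc1O
Why: Mannich-base exchange: the acidic pyranone protonates the amine, thermal β-elimination gives α-methylidene ketone 23 and the free ring carbon of the pyranone adds to it (Michael addition); C9 stays epimerizable and settles with the CH2-pyranone equatorial, trans to the C10 methyl, the only chair arrangement of ring B without a syn-axial carbon contact.

Step 12
Reactants: 24 hydroxypyranone ketone
Product: 25 methyl 6-methoxy-2-methyl-4-oxo-5-{[(3S,4R,5R,9R,10R)-3-(TBSO)-4-(3-hydroxy-3-methylbutyl)-4,10-dimethyl-8-oxo-decalin-9-yl]methyl}-4H-pyran-3-carboxylate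
Conditions: MeOTf, 2,6-di-tert-butyl-4-methylpyridine, CH2Cl2, 0 °C → rt
Reagents that add atoms: methyl triflate, COS(=O)(=O)C(F)(F)F
Why: O-methylation of the neutral 4-hydroxy-2-pyranone with a hard methylating agent takes place at the lactone carbonyl oxygen and gives the 2-methoxy-4-pyranone regioisomer; the hindered base scavenges TfOH and the tertiary alcohol is not methylated at this stoichiometry.

Step 13
Reactants: 25 methoxypyranone ketone
Product: 26 methyl 6-methoxy-2-methyl-4-oxo-5-{[(3S,4R,5R,9S,10S)-3-(TBSO)-4-(3-hydroxy-3-methylbutyl)-4,10-dimethyl-8-methylidene-decalin-9-yl]methyl}-4H-pyran-3-carboxylate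
Conditions: Zn, CH2Br2, TiCl4, THF–CH2Cl2, 0 °C → rt
Reagents that add atoms: dibromomethane, BrCBr
Why: Takai–Lombardo methylenation: the non-basic zinc/titanium methylene reagent converts the hindered, enolizable C8 ketone into the exocyclic alkene without epimerizing C9 and leaves the ester and the pyranone carbonyl alone; the descriptors at C9 and C10 change only because the CIP rank of C8 changes.

Step 14
Reactants: 26 methylidene alcohol
Product: 27 3-O-TBS ether of the target (tertiary formate)
Conditions: acetic formic anhydride, pyridine, DMAP (cat.), CH2Cl2, 0 °C → rt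
Reagents that add atoms: acetic formic anhydride, CC(=O)OC=O
Why: acyl transfer from the mixed anhydride at its more electrophilic formyl carbon to the only free hydroxyl, the tertiary alcohol, under nucleophilic catalysis.

Step 15
Reactants: 27 3-O-TBS ether of the target
Product: 28 target, methyl 5-{[(3S,4R,5R,9S,10S)-4-(3-formyloxy-3-methylbutyl)-3-hydroxy-4,10-dimethyl-8-methylidene-decalin-9-yl]methyl}-6-methoxy-2-methyl-4-oxo-4H-pyran-3-carboxylate
Conditions: HF·pyridine, pyridine–THF, 0 °C → rt
Reagents that add atoms: none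
Why: fluoride-mediated Si–O cleavage under buffered conditions that spare the base-labile tertiary formate, the exocyclic alkene and the methoxypyranone.

## Compound list

1 | 6-methoxy-1-tetralone | COc1ccc2c(c1)CCCC2=O | starting material
2 | 6-methoxy-1-methyl-tetralin-1-ol | COc1ccc2c(c1)CCCC2(C)O | intermediate
3 | 7-methoxy-4-methyl-1,2-dihydronaphthalene | COc1ccc2c(c1)CCC=C2C | intermediate
4 | rac-6-methoxy-1-methyl-1,2-epoxytetralin | COc1ccc2c(c1)CCC3OC23C | intermediate
5 | rac-6-methoxy-1-methyl-2-tetralone | COc1ccc2c(c1)CCC(=O)C2C | intermediate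
6 | (R)-1-phenylethylamine | C[C@@H](N)c1ccccc1 | starting material
7 | methyl acrylate | C=CC(=O)OC | starting material
8 | N-[(R)-1-phenylethyl] ketimine of 5 (reacts as the enamine tautomer) | COc1ccc2c(c1)CCC(=N[C@H](C)c3ccccc3)C2C | intermediate
9 | N-[(R)-1-phenylethyl] imine of keto ester 10 | COC(=O)CC[C@@]1(C)C(=N[C@H](C)c3ccccc3)CCc2cc(OC)ccc21 | intermediate
10 | methyl 3-[(1R)-6-methoxy-1-methyl-2-oxo-tetralin-1-yl]propanoate | COC(=O)CC[C@@]1(C)C(=O)CCc2cc(OC)ccc21 | intermediate
11 | methyl 3-[(1R,2S)-2-hydroxy-6-methoxy-1-methyl-tetralin-1-yl]propanoate | COC(=O)CC[C@@]1(C)[C@@H](O)CCc2cc(OC)ccc21 | intermediate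
12 | cis-fused δ-lactone of 11 (C2–O and the C1 chain cis) | COc1ccc2c(c1)CC[C@@H]3OC(=O)CC[C@]23C | intermediate
13 | (1R,2S)-1-(3-hydroxy-3-methylbutyl)-6-methoxy-1-methyl-tetralin-2-ol | COc1ccc2c(c1)CC[C@H](O)[C@]2(C)CCC(C)(C)O | intermediate
14 | 2-O-TBS ether of 13 | COc1ccc2c(c1)CC[C@H](O[Si](C)(C)C(C)(C)C)[C@]2(C)CCC(C)(C)O | intermediate
15 | (3S,4R)-3-(TBSO)-4-(3-hydroxy-3-methylbutyl)-8-methoxy-4-methyl-decal-5(10),7-diene | COC1=CCC2=C(C1)CC[C@H](O[Si](C)(C)C(C)(C)C)[C@]2(C)CCC(C)(C)O | intermediate
16 | (3S,4R)-3-(TBSO)-4-(3-hydroxy-3-methylbutyl)-4-methyl-decal-5(10)-en-8-one | O=C1CCC2=C(C1)CC[C@H](O[Si](C)(C)C(C)(C)C)[C@]2(C)CCC(C)(C)O | intermediate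
17 | (3S,4R,5R)-3-(TBSO)-4-(3-hydroxy-3-methylbutyl)-4-methyl-decal-9-en-8-one | O=C1CC[C@H]2[C@@](C)(CCC(C)(C)O)[C@@H](O[Si](C)(C)C(C)(C)C)CCC2=C1 | intermediate
18 | C8 trimethylsilyl enol ether (C8=C9) of the cis-fused C10-methyl ketone, tertiary OH as TMS ether | C[Si](C)(C)OC1=C[C@]2(C)CC[C@H](O[Si](C)(C)C(C)(C)C)[C@](C)(CCC(C)(C)O[Si](C)(C)C)[C@@H]2CC1 | intermediate
19 | (3S,4R,5R,10R)-9-(dimethylaminomethyl)-3-(TBSO)-4-(3-hydroxy-3-methylbutyl)-4,10-dimethyl-decalin-8-one, cis-fused, C9 epimers | O=C1CC[C@H]2[C@@](C)(CCC(C)(C)O)[C@@H](O[Si](C)(C)C(C)(C)C)CC[C@@]2(C)C1CN(C)C | intermediate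
20 | malonyl dichloride | O=C(Cl)CC(=O)Cl | starting material
21 | methyl acetoacetate | COC(=O)CC(C)=O | starting material
22 | methyl 4-hydroxy-2-methyl-6-oxo-6H-pyran-3-carboxylate | COC(=O)c1c(C)oc(=O)cc1O | intermediate
23 | (3S,4R,5R,10R)-3-(TBSO)-4-(3-hydroxy-3-methylbutyl)-4,10-dimethyl-9-methylidene-decalin-8-one | O=C1CC[C@H]2[C@@](C)(CCC(C)(C)O)[C@@H](O[Si](C)(C)C(C)(C)C)CC[C@@]2(C)C1=C | intermediate
24 | methyl 4-hydroxy-2-methyl-6-oxo-5-{[(3S,4R,5R,9R,10R)-3-(TBSO)-4-(3-hydroxy-3-methylbutyl)-4,10-dimethyl-8-oxo-decalin-9-yl]methyl}-6H-pyran-3-carboxylate | O=C1CC[C@H]2[C@@](C)(CCC(C)(C)O)[C@@H](O[Si](C)(C)C(C)(C)C)CC[C@@]2(C)[C@H]1Cc1c(O)c(C(=O)OC)c(C)oc1=O | intermediate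
25 | methyl 6-methoxy-2-methyl-4-oxo-5-{[(3S,4R,5R,9R,10R)-3-(TBSO)-4-(3-hydroxy-3-methylbutyl)-4,10-dimethyl-8-oxo-decalin-9-yl]methyl}-4H-pyran-3-carboxylate | O=C1CC[C@H]2[C@@](C)(CCC(C)(C)O)[C@@H](O[Si](C)(C)C(C)(C)C)CC[C@@]2(C)[C@H]1Cc1c(OC)oc(C)c(C(=O)OC)c1=O | intermediate
26 | methyl 6-methoxy-2-methyl-4-oxo-5-{[(3S,4R,5R,9S,10S)-3-(TBSO)-4-(3-hydroxy-3-methylbutyl)-4,10-dimethyl-8-methylidene-decalin-9-yl]methyl}-4H-pyran-3-carboxylate | C=C1CC[C@H]2[C@@](C)(CCC(C)(C)O)[C@@H](O[Si](C)(C)C(C)(C)C)CC[C@@]2(C)[C@H]1Cc1c(OC)oc(C)c(C(=O)OC)c1=O | intermediate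
27 | 3-O-TBS ether of the target (tertiary formate in place) | C=C1CC[C@H]2[C@@](C)(CCC(C)(C)OC=O)[C@@H](O[Si](C)(C)C(C)(C)C)CC[C@@]2(C)[C@H]1Cc1c(OC)oc(C)c(C(=O)OC)c1=O | intermediate
28 | methyl 5-{[(3S,4R,5R,9S,10S)-4-(3-formyloxy-3-methylbutyl)-3-hydroxy-4,10-dimethyl-8-methylidene-decalin-9-yl]methyl}-6-methoxy-2-methyl-4-oxo-4H-pyran-3-carboxylate | C=C1CC[C@H]2[C@@](C)(CCC(C)(C)OC=O)[C@@H](O)CC[C@@]2(C)[C@H]1Cc1c(OC)oc(C)c(C(=O)OC)c1=O | target

## Step count and risks

Total: 15 steps. Longest linear sequence: 14 steps (steps 1–9 and 11–15; step 10 is the one-step side branch).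

The three steps most likely to fail:

- **Step 8 (C5 by catalyst-controlled enone transposition).** The C4 methyl and C4 side chain are sterically similar, so the substrate's own preference at C5 is small, and the catalyst has not been shown on a tetrasubstituted, ring-fusion β,γ-alkene. The fallback sets out from 16 and comes back at 17. It drops catalyst control for thermodynamic control with recycling: 16 is equilibrated with DBU in CH2Cl2 through the extended dienolate to a mixture of 17 and the C5-epimeric enone F1. The two are separated on silica, and F1 is returned to the same equilibration until it is consumed.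

- **Step 9 (quaternary C10 methyl by cuprate addition to a hindered β,β-disubstituted enone).** The fallback sets out from 17 and comes back at 19. It replaces conjugate addition by a hydroxyl-directed cyclopropanation and reductive ring opening. Luche reduction (NaBH4, CeCl3, MeOH, −78 °C) gives the pseudo-equatorial allylic alcohol F2, with OH on the face of H5. Simmons–Smith cyclopropanation (Et2Zn, CH2I2), directed by that hydroxyl, gives the cyclopropyl carbinol F3. Dess–Martin oxidation gives the cyclopropyl ketone F4. Li in NH3 then cleaves the exocyclic cyclopropane bond that overlaps with the carbonyl, leaving the CH2 on C10 as the angular methyl, cis to H5. The C9 lithium enolate so formed is trapped with Eschenmoser's salt in THF to give 19.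

- **Step 11 (thermal Mannich exchange and the C9 configuration).** The strained cis-decalin makes the equilibrium position at C9 hard to predict, and the adduct may sit as a cyclic hemiketal.

## Further compounds

F1 | step 8 | (3S,4R,5S)-3-(TBSO)-4-(3-hydroxy-3-methylbutyl)-4-methyl-decal-9-en-8-one (C5 epimer of 17) | O=C1CC[C@@H]2[C@@](C)(CCC(C)(C)O)[C@@H](O[Si](C)(C)C(C)(C)C)CCC2=C1
F2 | step 9 | C8 allylic alcohol of 17 (OH on the face of H5, C9=C10 retained) | O[C@@H]1CC[C@H]2[C@@](C)(CCC(C)(C)O)[C@@H](O[Si](C)(C)C(C)(C)C)CCC2=C1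
F3 | step 9 | 9,10-methano (cyclopropane) carbinol, CH2 on the face of the C8 hydroxyl and H5 | O[C@@H]1CC[C@H]2[C@@](C)(CCC(C)(C)O)[C@@H](O[Si](C)(C)C(C)(C)C)CC[C@]23C[C@H]13
F4 | step 9 | 9,10-methano-decalin-8-one (cyclopropyl ketone) | O=C1CC[C@H]2[C@@](C)(CCC(C)(C)O)[C@@H](O[Si](C)(C)C(C)(C)C)CC[C@]23C[C@H]13
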